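**Retrosynthetic overview**
- The C1 carbinol comes last, from an (S)-4-aryl-5-methoxy-1-tetralone by oxazaborolidine-controlled ketone reduction; the aryl acetate is cleaved in the same flask.
- Key disconnection: the bond between tetralone C4 and the naphthyl carbon. It is formed by hydrogen-atom abstraction from the unfunctionalised benzylic C4–H of 5-methoxy-1-tetralone and enantioselective nickel capture of the radical with a 4-bromo-1-naphthyl acetate, which sets 4S.
- Both halves draw on one batch of ortho-lithiated anisole, made once and divided in two.
- Tetralone half: the aryl metal is alkylated with methyl 4-bromobutanoate, then closed by Friedel–Crafts acylation. Naphthol half: the aryllithium adds to cyclobutanone, radical ring expansion gives 8-methoxy-1-tetralone, which is dehydrogenated, para-brominated and acetylated.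
- Ring order: the saturated ring of the tetralone half (step 3), the second ring of the naphthol half (step 5, aromatised in step 6); no ring is formed after the union.

Assumption: the target is the cis-(1S,4S) isomer encoded by the SMILES; the ligand antipode in step 8 is chosen as the one that gives 4S, to be fixed by a test reaction.

**Step 1**
Reactants: 1 anisole
Product: 2 2-lithioanisole (2-methoxyphenyllithium; kept as a titrated Et2O stock solution)
Conditions: n-BuLi (0.95 equiv), TMEDA (1.0 equiv), Et2O, 0 °C to rt, 2 h; titrate, use the same day
Reagents that add atoms: n-butyllithium [Li]CCCC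
Why: Methoxy-directed ortho-lithiation (directed ortho-metalation); a slight deficit of n-BuLi leaves no alkyllithium behind, so the one solution can be divided between steps 2 and 4.

**Step 2**
Reactants: 2 2-lithioanisole; 3 methyl 4-bromobutanoate
Product: 5 methyl 4-(2-methoxyphenyl)butanoate, via 2-methoxyphenylmagnesium bromide 4 (not isolated)
Conditions: MgBr2·OEt2 (1.05 equiv), Et2O, 0 °C; then slow addition to 3 and Fe(acac)3 (5 mol%), THF, 0 °C
Reagents that add atoms: none
Why: Transmetalation to the milder Grignard reagent, then an iron-catalysed Kumada-type aryl–alkyl coupling (the TMEDA already present is a helpful additive) that is faster than addition to the ester at 0 °C.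

**Step 3**
Reactants: 5 methyl 4-(2-methoxyphenyl)butanoate
Product: 6 5-methoxy-3,4-dihydronaphthalen-1(2H)-one
Conditions: polyphosphoric acid, 95 °C, 2 h
Reagents that add atoms: none
Why: Intramolecular Friedel–Crafts acylation; the ester is cleaved to the acylium ion in hot acid and can only close a six-membered ring onto the one free position ortho to the side chain.

**Step 4**
Reactants: 2 2-lithioanisole; 7 cyclobutanone
Product: 8 1-(2-methoxyphenyl)cyclobutan-1-ol
Conditions: 2 (1.1 equiv), Et2O, then 7, −78 °C to rt; H2O work-up
Reagents that add atoms: none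
Why: 1,2-Addition of the aryllithium to the strained, highly electrophilic cyclobutanone.

**Step 5**
Reactants: 8 1-(2-methoxyphenyl)cyclobutan-1-ol
Product: 9 8-methoxy-3,4-dihydronaphthalen-1(2H)-one
Conditions: AgNO3 (20 mol%), K2S2O8 (2.5 equiv), CH2Cl2/H2O 1:1, 30 °C
Reagents that add atoms: none
Why: Radical ring expansion of a 1-arylcyclobutanol; the silver/persulfate-generated alkoxy radical undergoes strain-driven beta-scission, the gamma-aroyl alkyl radical closes onto the only free ortho position, and oxidation rearomatises the ring.

**Step 6**
Reactants: 9 8-methoxy-3,4-dihydronaphthalen-1(2H)-one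
Product: 10 8-methoxynaphthalen-1-ol
Conditions: Pd(OCOCF3)2 (5 mol%), 2-(dimethylamino)pyridine (10 mol%), TsOH (20 mol%), O2 (1 atm), DMSO, 80 °C
Reagents that add atoms: none
Why: Palladium-catalysed aerobic dehydrogenation (alpha-palladation, beta-hydride elimination, tautomerisation) turns the tetralone into the naphthol with O2 as the terminal oxidant.

**Step 7**
Reactants: 10 8-methoxynaphthalen-1-ol
Product: 12 4-bromo-8-methoxynaphthalen-1-yl acetate, via 4-bromo-8-methoxynaphthalen-1-ol 11 (not isolated)
Conditions: NBS (1.0 equiv), MeCN, −20 °C; then pyridine, Ac2O, DMAP (5 mol%), 0 °C to rt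
Reagents that add atoms: N-bromosuccinimide O=C1CCC(=O)N1Br; acetic anhydride CC(=O)OC(C)=O
Why: Electrophilic aromatic bromination goes para to the free hydroxyl, the strongest donor, and acetylation in the same flask masks the naphthol for the nickel step.

**Step 8 (key step)**
Reactants: 6 5-methoxy-3,4-dihydronaphthalen-1(2H)-one (3 equiv, excess recovered); 12 4-bromo-8-methoxynaphthalen-1-yl acetate
Product: 13 (4S)-4-(4-acetoxy-5-methoxynaphthalen-1-yl)-5-methoxy-3,4-dihydronaphthalen-1(2H)-one
Conditions: NiCl2·DME (10 mol%), C2-symmetric 4,4'-di-tert-butyl-1,1'-diaryl-2,2'-bis(2-imidazoline) ligand (12 mol%, the enantiomer that delivers (4S)-13), Ir[dF(CF3)ppy]2(dtbbpy)PF6 (2 mol%), 4,4'-dimethoxybenzophenone (25 mol%), K2HPO4 (2 equiv), PhCF3/MeCN, 450 nm LEDs, rt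
Reagents that add atoms: none
Why: Proposed new method: a bromine radical released from the photo-oxidised aryl nickel bromide (or the triplet diaryl ketone) abstracts the weakest, most hydridic C–H of 6, the benzylic C4–H next to the methoxy-bearing ring carbon (the alpha-keto C2–H is polarity-mismatched), the planar C4 radical is captured by the chiral aryl nickel complex, and reductive elimination from trivalent nickel forms the C4–naphthyl bond and sets 4S under ligand control; the closest known reaction type is the enantioselective nickel/photoredox benzylic C–H arylation of simple alkylarenes with aryl bromides.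

**Step 9**
Reactants: 13 (4S)-4-(4-acetoxy-5-methoxynaphthalen-1-yl)-5-methoxy-3,4-dihydronaphthalen-1(2H)-one
Product: 15 (1S,4S)-4-(4-hydroxy-5-methoxynaphthalen-1-yl)-5-methoxy-1,2,3,4-tetrahydronaphthalen-1-ol, via O-acetyl cis-carbinol 14 (not isolated)
Conditions: (R)-2-methyl-CBS-oxazaborolidine (15 mol%), BH3·THF (2 equiv), THF, −20 °C; MeOH quench; then K2CO3 (cat.), MeOH, rt, N2
Reagents that add atoms: none
Why: Corey–Bakshi–Shibata reduction with the (R)-catalyst gives the (1S)-carbinol (aryl as the large group), by hydride delivery anti to the pseudo-axial C4 aryl group, so the cis product is the matched case; base methanolysis then removes the aryl acetate.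

**Compound list**
1 | anisole | COc1ccccc1 | starting material
2 | 2-lithioanisole (2-methoxyphenyllithium) | COc1ccccc1[Li] | intermediate
3 | methyl 4-bromobutanoate | COC(=O)CCCBr | starting material
4 | 2-methoxyphenylmagnesium bromide | COc1ccccc1[Mg]Br | intermediate
5 | methyl 4-(2-methoxyphenyl)butanoate | COC(=O)CCCc1ccccc1OC | intermediate
6 | 5-methoxy-3,4-dihydronaphthalen-1(2H)-one | COc1cccc2c1CCCC2=O | intermediate
7 | cyclobutanone | O=C1CCC1 | starting material
8 | 1-(2-methoxyphenyl)cyclobutan-1-ol | COc1ccccc1C1(O)CCC1 | intermediate
9 | 8-methoxy-3,4-dihydronaphthalen-1(2H)-one | COc1cccc2c1C(=O)CCC2 | intermediate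
10 | 8-methoxynaphthalen-1-ol | COc1cccc2cccc(O)c12 | intermediate
11 | 4-bromo-8-methoxynaphthalen-1-ol | COc1cccc2c(Br)ccc(O)c12 | intermediate
12 | 4-bromo-8-methoxynaphthalen-1-yl acetate | COc1cccc2c(Br)ccc(OC(C)=O)c12 | intermediate
13 | (4S)-4-(4-acetoxy-5-methoxynaphthalen-1-yl)-5-methoxy-3,4-dihydronaphthalen-1(2H)-one | COc1cccc2c1[C@H](c1ccc(OC(C)=O)c3c(OC)cccc13)CCC2=O | intermediate
14 | 4-[(1S,4S)-4-hydroxy-8-methoxy-1,2,3,4-tetrahydronaphthalen-1-yl]-8-methoxynaphthalen-1-yl acetate | COc1cccc2c1[C@H](c1ccc(OC(C)=O)c3c(OC)cccc13)CC[C@@H]2O | intermediate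
15 | (1S,4S)-4-(4-hydroxy-5-methoxynaphthalen-1-yl)-5-methoxy-1,2,3,4-tetrahydronaphthalen-1-ol | COc1cccc2c1[C@H](c1ccc(O)c3c(OC)cccc13)CC[C@@H]2O | target

**Totals**
Total step count: 9. Longest linear sequence: 7 steps (steps 1, 4, 5, 6, 7, 8, 9 from anisole).

**Three steps most likely to fail**

Step 8 is the main risk. The secondary benzylic radical sits next to a peri methoxy group and must be captured by a hindered 1-naphthyl nickel species. The enantioselectivity is untested on a cyclic ketone substrate, and beta-hydride loss to 5-methoxy-1-naphthol is a possible leak. The fallback sets out from 6 and comes back at 13. Radical benzylic bromination of 6 (NBS, AIBN cat., PhCF3, 80 °C) gives rac-4-bromo-5-methoxy-3,4-dihydronaphthalen-1(2H)-one F1. F1 is used at once in a stereoconvergent nickel-catalysed reductive cross-electrophile coupling with 12 (NiBr2·diglyme, chiral bis(oxazoline) ligand, Mn powder, NaI, TMSCl cat., dioxane, rt), where the radical arises by halogen abstraction instead of C–H abstraction. Any minor enantiomer of 13 shows up after step 9 as the trans diastereomer and can be removed by chromatography.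

Step 5 is the second risk. The electron-rich anisole ring can be over-oxidised by silver/persulfate, and the ortho methoxy group may slow the ring closure. The fallback sets out from 2 and comes back at 10, bypassing 8 and 9 by an anionic benzannulation. Compound 2 is quenched with N,N-diethylcarbamoyl chloride (THF, −78 °C) to give N,N-diethyl-2-methoxybenzamide F2. Amide-directed ortho-lithiation (s-BuLi, TMEDA, THF, −78 °C) gives N,N-diethyl-2-lithio-6-methoxybenzamide F3, which is trapped with allyl bromide to give 2-allyl-N,N-diethyl-6-methoxybenzamide F4. LDA (2.2 equiv, THF, 0 °C to rt) then closes the allyl anion onto the amide and expels diethylamide, giving 10 directly.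

Step 2 is the third risk. An ortho-substituted aryl Grignard reagent must couple with an ester-bearing alkyl bromide without attacking the ester. The fallback sets out from 4, made from 2 by the transmetalation of step 2, and comes back at 6. Compound 4 is added to succinic anhydride (THF, −40 °C; dilute aqueous HBr work-up) to give 4-(2-methoxyphenyl)-4-oxobutanoic acid F5. Hydrogenolysis of the aryl ketone (H2, Pd/C, AcOH, cat. HClO4, 60 °C) gives 4-(2-methoxyphenyl)butanoic acid F6, which cyclises under the conditions of step 3 to 6.

**Further compounds**
F1 | step 8 | rac-4-bromo-5-methoxy-3,4-dihydronaphthalen-1(2H)-one | COc1cccc2c1C(Br)CCC2=O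
F2 | step 5 | N,N-diethyl-2-methoxybenzamide | CCN(CC)C(=O)c1ccccc1OC
F3 | step 5 | N,N-diethyl-2-lithio-6-methoxybenzamide | CCN(CC)C(=O)c1c([Li])cccc1OC
F4 | step 5 | 2-allyl-N,N-diethyl-6-methoxybenzamide | CCN(CC)C(=O)c1c(CC=C)cccc1OC
F5 | step 2 | 4-(2-methoxyphenyl)-4-oxobutanoic acid | COc1ccccc1C(=O)CCC(=O)O
F6 | step 2 | 4-(2-methoxyphenyl)butanoic acid | COc1ccccc1CCCC(=O)O
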